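**Plan**

- Locants: unprimed for the flavone with the 7-methoxy group (rings A, C, B), double-primed for the flavone with the 4-methoxyphenyl group (rings A'', C''); the biaryl bond is C3'–C8''.
- Retrosynthesis: the four benzyl ethers are removed first, then the pyranone bonds O1–C2 and O1''–C2'' are cut, then C2–C3 and C2''–C3'' together, then the two aryl ester C–O bonds, and last the C3'–C8'' biaryl bond.
- Enabling feature: C3 and C3'' are acetophenone methyl carbons and C2 and C2'' are aroyl carbons. Ring B (through C1') is the aroyl donor for ring C, ring A'' is the acetophenone of ring C'', and each acetyl group has an ortho oxygen (the later O1 and O1'') that can hold its acyl partner as an ester.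
- Forward: Suzuki coupling of a ring A'' iodophenol with a ring B boronate (carboxyl carried as a formyl group) gives the biaryl; anisoylation, oxidation to the acid and esterification with the ring A phenol give the diester.
- A twofold Baker–Venkataraman shift then builds both 1,3-diketones in one operation, acid closes rings C and C'' together, and hydrogenolysis frees the four phenols.
- Stereochemistry: the target has no stereocentre and its biaryl axis is not configurationally defined, so nothing has to be controlled.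

Key step: step 10

Remark: the 1,3-diketones are drawn and named as diketo tautomers although they are expected to exist mainly as chelated enols; this does not change the chemistry. Compounds 1, 4, 8 and 11 are taken as commercially available.

**Route**

Step 1
Reactants: 1 2',4',6'-trihydroxyacetophenone
Product: 2 1-[2,4-bis(benzyloxy)-6-hydroxyphenyl]ethan-1-one
Conditions: BnBr (2.1 equiv), K2CO3, DMF, rt
Reagents that add atoms: benzyl bromide, BrCc1ccccc1
Why: Williamson etherification in which the two non-chelated phenols are alkylated while the third, hydrogen-bonded to the acetyl carbonyl, is far less nucleophilic and should stay free with two equivalents of halide.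

Step 2
Reactants: 2 1-[2,4-bis(benzyloxy)-6-hydroxyphenyl]ethan-1-one
Product: 3 1-[4,6-bis(benzyloxy)-2-hydroxy-3-iodophenyl]ethan-1-one
Conditions: NIS (1.05 equiv), DMF, 0 °C to rt, dark
Reagents that add atoms: N-iodosuccinimide, O=C1CCC(=O)N1I
Why: Electrophilic aromatic iodination in which the free phenol directs the iodonium source to its own ortho position, the carbon that becomes C8''.

Step 3
Reactants: 4 3-bromo-4-hydroxybenzaldehyde
Product: 5 4-(benzyloxy)-3-bromobenzaldehyde
Conditions: BnBr (1.1 equiv), K2CO3, DMF, 60 °C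
Reagents that add atoms: benzyl bromide, BrCc1ccccc1
Why: Williamson etherification of an acidic phenol, which protects the later 4'-OH with the same group used on the other rings.

Step 4
Reactants: 5 4-(benzyloxy)-3-bromobenzaldehyde
Product: 6 4-(benzyloxy)-3-(4,4,5,5-tetramethyl-1,3,2-dioxaborolan-2-yl)benzaldehyde
Conditions: B2pin2 (1.2 equiv), PdCl2(dppf) (3 mol %), KOAc (3 equiv), 1,4-dioxane, 90 °C
Reagents that add atoms: bis(pinacolato)diboron, CC1(C)OB(OC1(C)C)B1OC(C)(C)C(C)(C)O1
Why: Miyaura borylation, in which zerovalent palladium inserts into the aryl bromide and acetate-assisted transmetalation with the diboron delivers the pinacol boronate; the aldehyde is tolerated under these weakly basic conditions.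

Step 5
Reactants: 3 1-[4,6-bis(benzyloxy)-2-hydroxy-3-iodophenyl]ethan-1-one; 6 4-(benzyloxy)-3-(4,4,5,5-tetramethyl-1,3,2-dioxaborolan-2-yl)benzaldehyde
Product: 7 3-[3-acetyl-4,6-bis(benzyloxy)-2-hydroxyphenyl]-4-(benzyloxy)benzaldehyde
Conditions: Pd(OAc)2 (5 mol %), SPhos (2-dicyclohexylphosphino-2',6'-dimethoxybiphenyl, 10 mol %), K3PO4 (3 equiv), toluene/H2O (10:1), 80 °C
Reagents that add atoms: none
Why: Suzuki–Miyaura coupling in which the bulky electron-rich biaryl phosphine should allow oxidative addition into the hindered iodide and reductive elimination of the tri-ortho-substituted biaryl; boron is placed on the less electron-rich ring to limit protodeboronation, and a ring B formyl group, unlike an allyl or aryl ester, is not attacked by zerovalent palladium or aqueous base.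

Step 6
Reactants: 7 3-[3-acetyl-4,6-bis(benzyloxy)-2-hydroxyphenyl]-4-(benzyloxy)benzaldehyde; 8 4-methoxybenzoyl chloride
Product: 9 2-acetyl-3,5-bis(benzyloxy)-6-[2-(benzyloxy)-5-formylphenyl]phenyl 4-methoxybenzoate
Conditions: 8 (1.5 equiv), Et3N (3 equiv), DMAP (0.2 equiv), CH2Cl2, 0 °C to rt
Reagents that add atoms: none
Why: DMAP-catalysed O-acylation of a phenol, where the acylpyridinium ion is reactive enough for the chelated, flanked hydroxyl and the aldehyde is inert.

Step 7
Reactants: 9 2-acetyl-3,5-bis(benzyloxy)-6-[2-(benzyloxy)-5-formylphenyl]phenyl 4-methoxybenzoate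
Product: 10 3-[3-acetyl-4,6-bis(benzyloxy)-2-(4-methoxybenzoyloxy)phenyl]-4-(benzyloxy)benzoic acid
Conditions: NaClO2 (3 equiv), NaH2PO4 (3 equiv), 2-methyl-2-butene (20 equiv), t-BuOH/THF/H2O, 0 °C to rt
Reagents that add atoms: sodium chlorite, [Na+].[O-]Cl=O
Why: Pinnick oxidation, in which chlorous acid converts the aryl aldehyde into the acid without touching the aryl ester, ketone or benzyl ethers, while the alkene traps hypochlorous acid before it can chlorinate the electron-rich rings; carrying the carboxyl as an aldehyde up to this point saves a carboxyl protecting group.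

Step 8
Reactants: 11 2',6'-dihydroxy-4'-methoxyacetophenone
Product: 12 1-[2-(benzyloxy)-6-hydroxy-4-methoxyphenyl]ethan-1-one
Conditions: BnBr (1.05 equiv), K2CO3, acetone, reflux
Reagents that add atoms: benzyl bromide, BrCc1ccccc1
Why: Williamson etherification that should stop after one alkylation, because the remaining hydroxyl is then held in a strong hydrogen bond to the acetyl carbonyl.

Step 9
Reactants: 10 3-[3-acetyl-4,6-bis(benzyloxy)-2-(4-methoxybenzoyloxy)phenyl]-4-(benzyloxy)benzoic acid; 12 1-[2-(benzyloxy)-6-hydroxy-4-methoxyphenyl]ethan-1-one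
Product: 13 2-acetyl-3-(benzyloxy)-5-methoxyphenyl 3-[3-acetyl-4,6-bis(benzyloxy)-2-(4-methoxybenzoyloxy)phenyl]-4-(benzyloxy)benzoate
Conditions: DCC (1.3 equiv), DMAP (0.3 equiv), CH2Cl2, rt
Reagents that add atoms: none
Why: Steglich esterification, the usual way to load a benzoic acid onto an ortho-hydroxyacetophenone, run under neutral conditions that leave the existing anisoate untouched.

Step 10
Reactants: 13 2-acetyl-3-(benzyloxy)-5-methoxyphenyl 3-[3-acetyl-4,6-bis(benzyloxy)-2-(4-methoxybenzoyloxy)phenyl]-4-(benzyloxy)benzoate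
Product: 14 1-[2-(benzyloxy)-6-hydroxy-4-methoxyphenyl]-3-[4-(benzyloxy)-3-{4,6-bis(benzyloxy)-2-hydroxy-3-[3-(4-methoxyphenyl)-3-oxopropanoyl]phenyl}phenyl]propane-1,3-dione
Conditions: LiN(SiMe3)2 (7 equiv), THF, −78 °C to 0 °C; then 1 M HCl
Reagents that add atoms: none
Why: Excess LiN(SiMe3)2 turns both acetyl groups into lithium enolates, each of which adds to the carbonyl of the aryl ester on the neighbouring phenol oxygen; the tetrahedral adducts collapse with loss of the phenoxides, so that C2–C3 and C2''–C3'' are formed, and deprotonation of the new 1,3-diketones drives the process. The closest known reaction type is the Baker–Venkataraman rearrangement of ortho-aroyloxyacetophenones, applied here to two such units in one molecule. No ring stays closed, since each transient six-membered adduct arises by 6-exo-trig attack and opens again, and no stereocentre is created. The step needs each acyl group to reach only its own acetyl carbon and needs migration to outrun ester cleavage; the first is secured by the ortho relationship within each unit, because any crossover would pass through a macrocyclic transition state, and the second by the hindered, non-nucleophilic amide base at low temperature. The two phenoxides set free are exactly the oxygens that become O1 and O1''.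

Step 11
Reactants: 14 the bis(1,3-diketone) of step 10
Product: 15 5,7-bis(benzyloxy)-8-{2-(benzyloxy)-5-[5-(benzyloxy)-7-methoxy-4-oxo-4H-chromen-2-yl]phenyl}-2-(4-methoxyphenyl)-4H-chromen-4-one
Conditions: p-TsOH·H2O (0.3 equiv), toluene, 90 °C
Reagents that add atoms: none
Why: Acid-catalysed cyclodehydration in which each free phenol adds to the distal carbonyl of its enolised diketone (6-exo-trig) and loss of water gives the 4H-chromen-4-one, closing rings C and C'' together; any incidental loss of a benzyl group is harmless because the next step removes all four.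

Step 12
Reactants: 15 the tetrabenzyl ether of step 11
Product: 16 putraflavone
Conditions: H2 (1 atm), 10% Pd/C, THF/MeOH (1:1), rt
Reagents that add atoms: none
Why: Catalytic hydrogenolysis of aryl benzyl ethers, which should leave the methyl ethers and the conjugated pyranone rings intact.

**Compound list**

1 | 2',4',6'-trihydroxyacetophenone | CC(=O)c1c(O)cc(O)cc1O | starting material
2 | 1-[2,4-bis(benzyloxy)-6-hydroxyphenyl]ethan-1-one | CC(=O)c1c(O)cc(OCc2ccccc2)cc1OCc1ccccc1 | intermediate
3 | 1-[4,6-bis(benzyloxy)-2-hydroxy-3-iodophenyl]ethan-1-one | CC(=O)c1c(O)c(I)c(OCc2ccccc2)cc1OCc1ccccc1 | intermediate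
4 | 3-bromo-4-hydroxybenzaldehyde | O=Cc1ccc(O)c(Br)c1 | starting material
5 | 4-(benzyloxy)-3-bromobenzaldehyde | O=Cc1ccc(OCc2ccccc2)c(Br)c1 | intermediate
6 | 4-(benzyloxy)-3-(4,4,5,5-tetramethyl-1,3,2-dioxaborolan-2-yl)benzaldehyde | O=Cc1ccc(OCc2ccccc2)c(c1)B1OC(C)(C)C(C)(C)O1 | intermediate
7 | 3-[3-acetyl-4,6-bis(benzyloxy)-2-hydroxyphenyl]-4-(benzyloxy)benzaldehyde | CC(=O)c1c(O)c(-c2cc(C=O)ccc2OCc2ccccc2)c(OCc2ccccc2)cc1OCc1ccccc1 | intermediate
8 | 4-methoxybenzoyl chloride | COc1ccc(cc1)C(Cl)=O | starting material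
9 | 2-acetyl-3,5-bis(benzyloxy)-6-[2-(benzyloxy)-5-formylphenyl]phenyl 4-methoxybenzoate | CC(=O)c1c(OC(=O)c2ccc(OC)cc2)c(-c2cc(C=O)ccc2OCc2ccccc2)c(OCc2ccccc2)cc1OCc1ccccc1 | intermediate
10 | 3-[3-acetyl-4,6-bis(benzyloxy)-2-(4-methoxybenzoyloxy)phenyl]-4-(benzyloxy)benzoic acid | CC(=O)c1c(OC(=O)c2ccc(OC)cc2)c(-c2cc(C(=O)O)ccc2OCc2ccccc2)c(OCc2ccccc2)cc1OCc1ccccc1 | intermediate
11 | 2',6'-dihydroxy-4'-methoxyacetophenone | CC(=O)c1c(O)cc(OC)cc1O | starting material
12 | 1-[2-(benzyloxy)-6-hydroxy-4-methoxyphenyl]ethan-1-one | CC(=O)c1c(O)cc(OC)cc1OCc1ccccc1 | intermediate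
13 | 2-acetyl-3-(benzyloxy)-5-methoxyphenyl 3-[3-acetyl-4,6-bis(benzyloxy)-2-(4-methoxybenzoyloxy)phenyl]-4-(benzyloxy)benzoate | CC(=O)c1c(OCc2ccccc2)cc(OC)cc1OC(=O)c1ccc(OCc2ccccc2)c(c1)-c1c(OCc2ccccc2)cc(OCc2ccccc2)c(C(C)=O)c1OC(=O)c1ccc(OC)cc1 | intermediate
14 | 1-[2-(benzyloxy)-6-hydroxy-4-methoxyphenyl]-3-[4-(benzyloxy)-3-{4,6-bis(benzyloxy)-2-hydroxy-3-[3-(4-methoxyphenyl)-3-oxopropanoyl]phenyl}phenyl]propane-1,3-dione | COc1ccc(cc1)C(=O)CC(=O)c1c(O)c(c(OCc2ccccc2)cc1OCc1ccccc1)-c1cc(ccc1OCc1ccccc1)C(=O)CC(=O)c1c(O)cc(OC)cc1OCc1ccccc1 | intermediate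
15 | 5,7-bis(benzyloxy)-8-{2-(benzyloxy)-5-[5-(benzyloxy)-7-methoxy-4-oxo-4H-chromen-2-yl]phenyl}-2-(4-methoxyphenyl)-4H-chromen-4-one | COc1ccc(-c2cc(=O)c3c(OCc4ccccc4)cc(OCc4ccccc4)c(-c4cc(-c5cc(=O)c6c(OCc7ccccc7)cc(OC)cc6o5)ccc4OCc4ccccc4)c3o2)cc1 | intermediate
16 | putraflavone | COc1ccc(-c2cc(=O)c3c(O)cc(O)c(-c4cc(-c5cc(=O)c6c(O)cc(OC)cc6o5)ccc4O)c3o2)cc1 | target

**Step count**

Total: 12 steps. Longest linear sequence: 9 steps (steps 1, 2, 5, 6, 7, 9, 10, 11, 12; the ring B branch through steps 3 and 4 is equally long).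

**Steps most likely to fail**

Step 5. Oxidative addition may be slow at an iodide flanked by a phenoxide and a benzyloxy group, the boronate may protodeboronate, and the aqueous base may start an aldol condensation between the formyl and acetyl groups. Fallback: reverse the order of acylation and coupling. Setting out from 3, the phenol is acylated with 8 (Et3N, DMAP, CH2Cl2) to give 2-acetyl-3,5-bis(benzyloxy)-6-iodophenyl 4-methoxybenzoate F1, a neutral and less electron-rich iodide. This is coupled with 6 under water-free fluoride activation (Pd(OAc)2, SPhos, CsF, 1,4-dioxane, 90 °C), which avoids both the phenoxide and aqueous base, and the route is rejoined at 9.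

Step 10. The acyl transfer may stay incomplete at one of the two sites, most likely the crowded one beside the biaryl bond, or the base may cleave an aryl ester instead of inducing migration, so that mixtures of half-rearranged and deacylated material result. Fallback: carry out the two acyl shifts one after the other, the crowded one first on a simpler substrate. Setting out from 10, LiN(SiMe3)2 (4.5 equiv, one being taken by the carboxylic acid) in THF at −78 °C to 0 °C should give 4-(benzyloxy)-3-{4,6-bis(benzyloxy)-2-hydroxy-3-[3-(4-methoxyphenyl)-3-oxopropanoyl]phenyl}benzoic acid F2. Treatment with p-TsOH·H2O in toluene at 90 °C closes ring C'' to 4-(benzyloxy)-3-[5,7-bis(benzyloxy)-2-(4-methoxyphenyl)-4-oxo-4H-chromen-8-yl]benzoic acid F3. Esterification with 12 (DCC, DMAP, CH2Cl2) gives 2-acetyl-3-(benzyloxy)-5-methoxyphenyl 4-(benzyloxy)-3-[5,7-bis(benzyloxy)-2-(4-methoxyphenyl)-4-oxo-4H-chromen-8-yl]benzoate F4. A single Baker–Venkataraman shift (LiN(SiMe3)2, THF) then gives 1-[2-(benzyloxy)-6-hydroxy-4-methoxyphenyl]-3-{4-(benzyloxy)-3-[5,7-bis(benzyloxy)-2-(4-methoxyphenyl)-4-oxo-4H-chromen-8-yl]phenyl}propane-1,3-dione F5, and acid cyclodehydration of it (p-TsOH·H2O, toluene, 90 °C) returns to the route at 15.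

Step 12. Partly debenzylated biflavones may precipitate on the catalyst and stall the reaction, or prolonged exposure may begin to reduce the C2–C3 and C2''–C3'' double bonds. Fallback: replace hydrogenolysis by Lewis acid debenzylation. Setting out from 15, BCl3 with pentamethylbenzene as benzyl cation scavenger in CH2Cl2 at −78 °C, followed by a methanol quench and aqueous work-up, should cleave the four benzyl ethers while the two non-chelated methyl ethers and the pyranone double bonds stay untouched. It arrives directly at 16; no new compound arises on the way (entry F0).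

**Further compounds**

F1 | step 5 | 2-acetyl-3,5-bis(benzyloxy)-6-iodophenyl 4-methoxybenzoate | CC(=O)c1c(OC(=O)c2ccc(OC)cc2)c(I)c(OCc2ccccc2)cc1OCc1ccccc1
F2 | step 10 | 4-(benzyloxy)-3-{4,6-bis(benzyloxy)-2-hydroxy-3-[3-(4-methoxyphenyl)-3-oxopropanoyl]phenyl}benzoic acid | COc1ccc(cc1)C(=O)CC(=O)c1c(O)c(c(OCc2ccccc2)cc1OCc1ccccc1)-c1cc(ccc1OCc1ccccc1)C(=O)O
F3 | step 10 | 4-(benzyloxy)-3-[5,7-bis(benzyloxy)-2-(4-methoxyphenyl)-4-oxo-4H-chromen-8-yl]benzoic acid | COc1ccc(-c2cc(=O)c3c(OCc4ccccc4)cc(OCc4ccccc4)c(-c4cc(C(=O)O)ccc4OCc4ccccc4)c3o2)cc1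
F4 | step 10 | 2-acetyl-3-(benzyloxy)-5-methoxyphenyl 4-(benzyloxy)-3-[5,7-bis(benzyloxy)-2-(4-methoxyphenyl)-4-oxo-4H-chromen-8-yl]benzoate | COc1ccc(-c2cc(=O)c3c(OCc4ccccc4)cc(OCc4ccccc4)c(-c4cc(C(=O)Oc5cc(OC)cc(OCc6ccccc6)c5C(C)=O)ccc4OCc4ccccc4)c3o2)cc1
F5 | step 10 | 1-[2-(benzyloxy)-6-hydroxy-4-methoxyphenyl]-3-{4-(benzyloxy)-3-[5,7-bis(benzyloxy)-2-(4-methoxyphenyl)-4-oxo-4H-chromen-8-yl]phenyl}propane-1,3-dione | COc1ccc(-c2cc(=O)c3c(OCc4ccccc4)cc(OCc4ccccc4)c(-c4cc(C(=O)CC(=O)c5c(O)cc(OC)cc5OCc5ccccc5)ccc4OCc4ccccc4)c3o2)cc1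
F0 | step 12 | none | none
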